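The earlier runs and the new flask come from a simulation for an exercise; scatter was added.

In this closed, stirred, isothermal vessel, substrate meets partner and second reagent together, and I want to know how much intermediate A stands at the end.

in all of them: substrate 0.20 M

|  | partner | second reagent | third reagent | remark | time |
|---|---|---|---|---|---|
| summer | 0.50 equiv | 1 equiv | 1.5 equiv | run made earlier |  |
| dusk | 9.3 equiv | 1 equiv | 1.5 equiv | run made earlier |  |
| north | 0.800 equiv | 1.00 equiv | 1.50 equiv |  | 15 min |
| south-east | 1.50 equiv | 1.00 equiv | 1.50 equiv |  | 15 min |
| north-west | 3.00 equiv | 1.00 equiv | 1.50 equiv |  | 15 min |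
| north-east | 6.00 equiv | 1.00 equiv | 1.50 equiv |  | 15 min |
| west | 12.0 equiv | 1.00 equiv | 1.50 equiv |  | 15 min |

| run | time / min | intermediate A / % | target / % |
|---|---|---|---|
| summer | 1.00 | 22.0 | 0.2 |
| summer | 2.50 | 27.3 | 0 |
| summer | 5.00 | 29.7 | 0.7 |
| summer | 8.00 | 27.5 | 0 |
| summer | 10.0 | 27.1 | 0 |
| dusk | 1.00 | 84.9 | 0.2 |
| dusk | 2.50 | 80.4 | 0 |
| dusk | 5.00 | 71.8 | 1.3 |
| dusk | 8.00 | 64.1 | 1.0 |
| dusk | 10.0 | 59.7 | 2.4 |

(standard deviation of a reading: 0.5 percentage points)

- the analysis behind the earlier runs scatters by 0.5 percentage points, standard deviation
- "hardly changes" means that all values lie within two and a half points (for a concentration: within two and a half percent of the largest)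

- amount of intermediate A at the end, in percent of the substrate charged for north, south-east, north-west, north-east, west, in this order
- how that number moves from the first to the last of them (rises, then falls / falls all the way / hardly changes / falls, then rises / rises all the way)

Each substrate either becomes A with partner or, as I read the runs, spends a second reagent on waste, and I take it that A is lost by spending a second reagent too. Second reagent is charged one to one with substrate, so once substrate has reacted, c(second reagent) equals c(A), the decay is second order, and the inverse of the A share climbs in a straight line. Dusk's first and last readings give its slope as 0.0552 min⁻¹, which as a reading puts the decay time at full charge near 18.1 min. The time allowed, 15 min, over that decay time is 0.829; I call this ratio N, a second-order Damköhler number. The end share is then the start share divided by one plus the start share times N, so it climbs with the start share and flattens. To test whether one number is enough, I carry summer's reading at 5.00 min forward with dusk's slope, which gives 27.4% at 10.0 min against 27.1% read, although the partner charges are 0.50 equiv and 9.3 equiv. Reckoned back along that line to zero time, the readings give a notional start share near 32.4% for summer and near 89.1% for dusk, and N turns these two shares into my estimates of 25.5% and 51.2%. I therefore expect the row to rise all the way.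

The forecast reads 38%, 50%, 59%, 58%, 42%, so its shape is rises, then falls, on the ground “So I take the loss as A + leftover partner”.

The flask gives 31.6%, 39.3%, 45.5%, 49.5%, 51.7%: rises all the way.

    substrate + second reagent → side product (k = 0.100 L mol⁻¹ s⁻¹)
    second reagent + intermediate A → intermediate B (k = 0.00470 L mol⁻¹ s⁻¹)
    third reagent + intermediate B → target (k = 0.00140 L mol⁻¹ s⁻¹)
    target ⇌ isomer of the product (K = 0.780, k = 0.00520 s⁻¹)
    substrate + partner → intermediate A (k = 0.0900 L mol⁻¹ s⁻¹)

Taking the start share as the charge less the side product, N gives 31.7% for north against 31.6%, and 52.1% for west against 51.7%. Part of what keeps A up in west is the shrinking supply of second reagent, acting together with the time allowed: west holds 51.7% of its second reagent at 15.0 min, level with A. With second reagent held at its charge, west ends at 39.3%, and at 150 min it holds 10.5% of A.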